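The fraction of its charge that a flask uses per day is, at one loading, a ratio of rate to enzyme. The flask and both earlier runs carry 0.02 mol%, so that fraction compares enzyme with enzyme directly.

| flask | starting material | enzyme | added ligand | remark |
|---|---|---|---|---|
| Wednesday's | 0.067 M | 0.02 mol% | 0.12 mM | run made earlier |
| Monday's | 0.15 M | 0.02 mol% | 0.12 mM | run made earlier |
| flask | 0.10 M | 0.02 mol% | 0.12 mM |  |

| run | time / d | product / % | starting material / % |
|---|---|---|---|
| Wednesday's | 0.250 | 21.2 | 78.7 |
| Wednesday's | 0.833 | 35.6 | 63.2 |
| Wednesday's | 1.25 | 45.0 | 54.8 |
| Wednesday's | 2.00 | 52.2 | 47.7 |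
| Wednesday's | 3.00 | 57.6 | 42.2 |
| Monday's | 0.250 | 62.3 | 37.9 |
| Monday's | 0.417 | 68.8 | 32.9 |
| Monday's | 0.833 | 77.8 | 22.3 |
| Monday's | 1.67 | 82.0 | 18.2 |
| Monday's | 3.00 | 86.2 | 14.5 |

(standard deviation of a reading: 1 percentage point)

1. apparent order in enzyme when 50 % of the starting material are converted (percent change of the rate of making product for one percent more enzyme charged)

With the main step alone and one charge of starting material, enzyme works unchanged, a given conversion arrives when enzyme times time reaches a fixed sum, and the rate there follows the enzyme: the order is 1.

Now add a loss of activity with age. More enzyme arrives sooner and younger, so the order rises above 1. If activity falls as a power of age, the order equals mean activity on the way over activity on arrival.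

The readings give a size. Wednesday's run uses 0.852 d⁻¹ of its charge in its first 0.250 d, and Monday's run uses 0.299 d⁻¹ between 0.250 d and 0.417 d, less than Wednesday's. Wednesday's run has 1.13 times Monday's amount left. Its own later slowing, from 0.133 d⁻¹ to 0.0550 d⁻¹, reads as a power of 4.20 in what is left. Removing that leaves fresh activity at 1.72 times aged activity, a rough reading given the scatter. Replacing the curve by the mean of its ends gives 1.36, the arrival ratio: mean activity on the way over activity on arrival.

The rest is a levelling. Late on, Wednesday's 0.0550 d⁻¹ stands beside Monday's 0.0490 d⁻¹ with 0.991 times Monday's amount left, at twice Monday's age, so, as far as these readings show, the fall appears over by then. This reckoning therefore stays at 1.36.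

The forecast differs: 1.1, between 0.7 and 1.7, while noting that “the rate collapses steeply and the conversions stall”.

The flask gives an order of 1.4, at half conversion after 0.445 d, beside the arrival ratio of 1.36 reckoned from the runs.

    starting material + enzyme → product + enzyme, rate k1*[starting material]^3*[enzyme]/(1 + ([starting material]/Kh1)^3) (0.133 M, k = 17800 M⁻³ min⁻¹)
    enzyme + added ligand ⇌ idle complex (K = 9300 M⁻¹, k = 10.4 M⁻¹ min⁻¹)

The flask's enzyme stands at 67.2 % of the catalyst charged after 0.300 d and 49.7 % after 1.50 d, the remainder being idle complex. Taken to the flask's enzyme of 49.5 % after 3.00 d, with the mean of the ends as before, the arrival ratio is 1.51, more than the 1.36 from the runs.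

(The readings are calculated from invented constants; noise was put on by code.)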